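**Plan**

- The retrosynthesis first cuts the C2–O bond of the allylic alcohol unit C6=C1–C2(OH) (hydroperoxide reduction, then a singlet-oxygen ene reaction that returns the alkene to C1=C2). It then cuts the three ester C–O bonds at O3, O5 and O7; no C–C bond is cut.
- The six-membered carbocycle with its exocyclic carbon C7 is bought as (−)-shikimic acid. Forward, the carboxyl group is reduced to C7H2OH, O7 is benzoylated, O5 acetylated and O3 benzoylated through a cis-3,4-orthobenzoate; the only rings made are temporary dioxolanes across O3/O4.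
- The enabling feature is the cyclohexene ring itself: the trisubstituted C1=C2 alkene lies between the C6 methylene and the pseudoaxial C3 benzoyloxy group, and the pseudoaxial C6–H stands on the alkene face opposite that ester. An ene reaction therefore puts oxygen on C2 and moves the alkene to C1=C6 with every acyl group already in place.
- C3, C4 and C5 are the untouched stereocentres of shikimic acid; C2 is set in the ene step by attack of singlet oxygen anti to the C3 benzoate (O2 trans to O3, cis to O5).

Key step: step 9

Remark: shikimate numbering is used throughout (C1 bears the exocyclic carbon C7, C3 to C5 are the oxygenated carbons, C6 is the ring methylene). In the systematic names of the hydroperoxide and the target, ring positions 3, 4, 5, 6 are shikimate C5, C4, C3, C2. CIP descriptors of untouched centres change in places only because neighbouring substituents change.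

**Route**

Step 1
Reactants: 1 (−)-shikimic acid, (3R,4S,5R)-3,4,5-trihydroxycyclohex-1-ene-1-carboxylic acid
Product: 2 methyl shikimate, methyl (3R,4S,5R)-3,4,5-trihydroxycyclohex-1-ene-1-carboxylate
Conditions: MeOH, camphor-10-sulfonic acid (cat.), reflux
Reagents that add atoms: methanol, CO
Why: Fischer esterification in methanol as solvent drives the conjugated acid to its methyl ester and touches none of the three carbinol centres.

Step 2
Reactants: 2 methyl shikimate
Product: 3 methyl (3R,4S,5R)-5-hydroxy-3,4-(isopropylidenedioxy)cyclohex-1-ene-1-carboxylate (cis-fused 3,4-acetonide, O5 free on the opposite face)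
Conditions: Me2C(OMe)2, 4-MeC6H4SO3H·H2O (cat.), acetone, rt; Et3N quench
Reagents that add atoms: 2,2-dimethoxypropane, COC(C)(C)OC
Why: acid-catalysed transacetalisation closes the dioxolane only across the cis 3,4-diol, because a five-membered acetal fused trans across O4/O5 would be strained, so O5 stays free.

Step 3
Reactants: 3 methyl 3,4-O-isopropylidene shikimate
Product: 4 (3R,4S,5R)-5-hydroxy-1-(hydroxymethyl)-3,4-(isopropylidenedioxy)cyclohex-1-ene (acetonide diol, O7 and O5 free)
Conditions: iBu2AlH (3.5 equiv), CH2Cl2, −78 to 0 °C; aq. potassium sodium tartrate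
Reagents that add atoms: none
Why: 1,2-reduction of the conjugated ester by the Lewis-acidic hydride iBu2AlH gives the primary allylic alcohol without touching the alkene or the acetonide, the free O5–H only consuming one hydride, and the step is placed here because no acyl group is yet present.

Step 4
Reactants: 4 acetonide diol; 5 benzoyl chloride
Product: 6 [(3R,4S,5R)-5-hydroxy-3,4-(isopropylidenedioxy)cyclohex-1-en-1-yl]methyl benzoate (7-O-benzoate, O5 free)
Conditions: BzCl (1.05 equiv), pyridine, CH2Cl2, −40 °C
Reagents that add atoms: benzoyl chloride (5), O=C(Cl)c1ccccc1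
Why: kinetic acylation through the N-benzoylpyridinium ion (nucleophilic acyl substitution) favours the unhindered primary allylic hydroxyl over the secondary C5 hydroxyl, which is flanked by the acetonide.

Step 5
Reactants: 6 7-O-benzoate
Product: 7 [(3R,4S,5R)-5-acetoxy-3,4-(isopropylidenedioxy)cyclohex-1-en-1-yl]methyl benzoate
Conditions: Ac2O, pyridine, 4-(dimethylamino)pyridine (cat.), CH2Cl2, 0 °C to rt
Reagents that add atoms: acetic anhydride, CC(=O)OC(C)=O
Why: nucleophile-catalysed acetylation of the only remaining hydroxyl (O5) leaves the C5–O bond intact, so the configuration at C5 is retained.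

Step 6
Reactants: 7 5-O-acetyl-7-O-benzoyl acetonide
Product: 8 [(3R,4R,5R)-5-acetoxy-3,4-dihydroxycyclohex-1-en-1-yl]methyl benzoate (cis 3,4-diol; same spatial arrangement as before)
Conditions: AcOH/H2O (4:1), 45 °C; toluene azeotrope
Reagents that add atoms: none
Why: acid hydrolysis of the isopropylidene ketal is far faster than hydrolysis of the primary benzoate or the secondary acetate, and the weakly acidic, base-free medium should not promote acetyl migration from O5 to O4.

Step 7
Reactants: 8 3,4-diol; 9 trimethyl orthobenzoate
Product: 10 [(3R,4S,5R)-5-acetoxy-3,4-(α-methoxybenzylidenedioxy)cyclohex-1-en-1-yl]methyl benzoate (2-methoxy-2-phenyl-1,3-dioxolane fused cis at C3/C4, both epimers at the orthoester carbon)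
Conditions: PhC(OMe)3 (1.5 equiv), camphor-10-sulfonic acid (cat.), CH2Cl2, rt; concentrate
Reagents that add atoms: trimethyl orthobenzoate (9), COC(OC)(OC)c1ccccc1
Why: acid-catalysed orthoester exchange with loss of two molecules of methanol ties the only vicinal diol into a cyclic orthobenzoate, and the configuration at the orthoester carbon is irrelevant because that centre is destroyed in the next step.

Step 8
Reactants: 10 cyclic 3,4-orthobenzoate
Product: 11 [(3R,4S,5R)-5-acetoxy-3-(benzoyloxy)-4-hydroxycyclohex-1-en-1-yl]methyl benzoate (3,7-dibenzoate 5-acetate, O4 free)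
Conditions: AcOH/H2O (4:1), rt; toluene azeotrope below 30 °C
Reagents that add atoms: water, O
Why: acid hydrolysis of the cyclic orthoester passes through the 2-phenyl-1,3-dioxolan-2-ylium ion and its water adduct, whose stereoelectronically controlled collapse is known to leave the ester on the axial oxygen of a cis-diol on a six-membered ring, here the pseudoaxial allylic O3, and the hydroxyl on the equatorial O4.

Step 9
Reactants: 11 3,7-di-O-benzoyl-5-O-acetyl triol with O4 free
Product: 12 [(3R,4S,5S,6S)-3-acetoxy-5-(benzoyloxy)-6-hydroperoxy-4-hydroxycyclohex-1-en-1-yl]methyl benzoate (C2 hydroperoxide, alkene at C1=C6, OOH trans to O3 and cis to O5)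
Conditions: O2 (1 atm), 5,10,15,20-tetraphenylporphyrin (1 mol%), white LED, acid-free CDCl3, 0 °C; evaporate cold
Reagents that add atoms: dioxygen, O=O
Why: Sensitised singlet oxygen adds to the trisubstituted C1=C2 alkene through a perepoxide-like transition state on the ring face that carries the C5 acetate, and its outer oxygen takes the pseudoaxial C6 hydrogen on that same face, so the C2–O bond forms while the alkene moves to C1=C6 (Schenck ene reaction, suprafacial). The closest known reaction type is the Schenck ene hydroperoxidation of trisubstituted cyclohexenes and of cyclohexenes bearing allylic acyloxy groups; no ring is closed or opened. The new stereocentre C2 is set by the substrate: with O4 and O5 equatorial in the half-chair, the C3 benzoate is pseudoaxial and screens its own face, while the only allylic hydrogen held perpendicular to the alkene plane, pseudoaxial H6, lies on the opposite face, so attack and abstraction are matched there and the hydroperoxide should come out trans to O3. The step needs oxygen on C2 with hydrogen taken from C6 rather than from C7 or C3; the hydrogens geminal to the two benzoyloxy groups are electronically deactivated, H3 is pseudoequatorial and lies near the alkene plane, and C7 sits on the less substituted side of the alkene, which the cis effect disfavours. The esters, the free C4 hydroxyl and the more electron-poor C1=C6 alkene of the product should not react further under these neutral conditions.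

Step 10
Reactants: 12 C2 hydroperoxide
Product: 13 [(3R,4S,5R,6S)-3-acetoxy-5-(benzoyloxy)-4,6-dihydroxycyclohex-1-en-1-yl]methyl benzoate, the target CNP0169028.1
Conditions: PPh3 (1.1 equiv), CH2Cl2, 0 °C; chromatography on neutral silica
Reagents that add atoms: none
Why: triphenylphosphine attacks the terminal oxygen of the hydroperoxide and leaves as Ph3P=O, so the O–O bond is reduced without breaking the C2–O bond and the C2 configuration is retained, under neutral conditions that should not move the acyl groups.

**Compound list**

1 | (−)-shikimic acid, (3R,4S,5R)-3,4,5-trihydroxycyclohex-1-ene-1-carboxylic acid | O=C(O)C1=C[C@@H](O)[C@@H](O)[C@H](O)C1 | starting material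
2 | methyl shikimate, methyl (3R,4S,5R)-3,4,5-trihydroxycyclohex-1-ene-1-carboxylate | COC(=O)C1=C[C@@H](O)[C@@H](O)[C@H](O)C1 | intermediate
3 | methyl (3R,4S,5R)-5-hydroxy-3,4-(isopropylidenedioxy)cyclohex-1-ene-1-carboxylate | COC(=O)C1=C[C@H]2OC(C)(C)O[C@H]2[C@H](O)C1 | intermediate
4 | (3R,4S,5R)-5-hydroxy-1-(hydroxymethyl)-3,4-(isopropylidenedioxy)cyclohex-1-ene | OCC1=C[C@H]2OC(C)(C)O[C@H]2[C@H](O)C1 | intermediate
5 | benzoyl chloride | O=C(Cl)c1ccccc1 | starting material
6 | [(3R,4S,5R)-5-hydroxy-3,4-(isopropylidenedioxy)cyclohex-1-en-1-yl]methyl benzoate | O=C(OCC1=C[C@H]2OC(C)(C)O[C@H]2[C@H](O)C1)c1ccccc1 | intermediate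
7 | [(3R,4S,5R)-5-acetoxy-3,4-(isopropylidenedioxy)cyclohex-1-en-1-yl]methyl benzoate | O=C(OCC1=C[C@H]2OC(C)(C)O[C@H]2[C@H](OC(C)=O)C1)c1ccccc1 | intermediate
8 | [(3R,4R,5R)-5-acetoxy-3,4-dihydroxycyclohex-1-en-1-yl]methyl benzoate | O=C(OCC1=C[C@@H](O)[C@@H](O)[C@H](OC(C)=O)C1)c1ccccc1 | intermediate
9 | trimethyl orthobenzoate, (trimethoxymethyl)benzene | COC(OC)(OC)c1ccccc1 | starting material
10 | [(3R,4S,5R)-5-acetoxy-3,4-(α-methoxybenzylidenedioxy)cyclohex-1-en-1-yl]methyl benzoate, both epimers at the orthoester carbon | O=C(OCC1=C[C@H]2OC(OC)(c3ccccc3)O[C@H]2[C@H](OC(C)=O)C1)c1ccccc1 | intermediate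
11 | [(3R,4S,5R)-5-acetoxy-3-(benzoyloxy)-4-hydroxycyclohex-1-en-1-yl]methyl benzoate | O=C(OCC1=C[C@@H](OC(=O)c2ccccc2)[C@@H](O)[C@H](OC(C)=O)C1)c1ccccc1 | intermediate
12 | [(3R,4S,5S,6S)-3-acetoxy-5-(benzoyloxy)-6-hydroperoxy-4-hydroxycyclohex-1-en-1-yl]methyl benzoate | CC(=O)O[C@@H]1C=C(COC(=O)c2ccccc2)[C@H](OO)[C@@H](OC(=O)c2ccccc2)[C@H]1O | intermediate
13 | [(3R,4S,5R,6S)-3-acetoxy-5-(benzoyloxy)-4,6-dihydroxycyclohex-1-en-1-yl]methyl benzoate (CNP0169028.1) | CC(=O)O[C@@H]1C=C(COC(=O)c2ccccc2)[C@H](O)[C@@H](OC(=O)c2ccccc2)[C@H]1O | target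

**Totals and risks**

Total step count: 10. Longest linear sequence: 10 steps (1 to 13).

Steps most likely to fail:

1. Step 9. The alkene of 11 is flanked by two acyloxy-bearing carbons, so oxygen transfer may be too slow, hydrogen may be taken from C7 instead of C6, or attack may occur on the face of the C3 ester. The fallback sets out from 7 and returns at 13, with the ene reaction moved ahead of the diol differentiation. Acetonide 7 has only one allylic ester, and its cis-fused dioxolane covers the O3/O4 face. It is photooxygenated (O2, 5,10,15,20-tetraphenylporphyrin, visible light) to the C2 hydroperoxide of the acetonide F1, which is reduced in the same flask with PPh3 to the acetonide allylic alcohol F2. Aqueous acetic acid then removes the acetonide to give the 2,3,4-triol F3. Trimethyl orthobenzoate 9 with catalytic camphor-10-sulfonic acid closes the cis 3,4-diol, in preference to the trans 2,3-diol, to the 3,4-orthobenzoate F4, and mild aqueous acetic acid opens it to 13. In this cyclohexene the C2 oxygen should sit pseudoaxial to avoid allylic strain with the C1 substituent, which makes O3 axial and O4 equatorial, so the benzoate is again expected on O3.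

2. Step 8. The orthoester may collapse toward the equatorial oxygen, or acid may promote benzoyl migration from O3 to O4, so that the ester ends up on the wrong oxygen. The fallback sets out from 2 and returns at 11, placing the O3 benzoate with no regiochemical choice. Methyl shikimate 2 with 2,2,3,3-tetramethoxybutane and catalytic camphor-10-sulfonic acid in methanol gives the 4,5-butane-2,3-diacetal of methyl shikimate F5, in which the trans-diequatorial diol is locked and O3 is free. iBu2AlH reduces the ester to the diacetal diol F6, and excess benzoyl chloride 5 in pyridine gives the diacetal 3,7-dibenzoate F7. Aqueous trifluoroacetic acid removes the diacetal to give the 3,7-dibenzoate 4,5-diol F8. Acetyl chloride with 2,4,6-collidine at −78 °C should then acetylate the less hindered O5, since O4 is flanked by the C3 benzoate, which gives 11.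

3. Step 4. Discrimination between the primary O7 and the secondary O5 hydroxyl may be lost, giving the dibenzoate. The fallback sets out from 3 and returns at 6, masking O5 before the reduction. Ester 3 with tert-butyldimethylsilyl chloride and imidazole gives the 5-O-silyl ester F9, and iBu2AlH reduces it to the 5-O-silyl primary alcohol F10. Benzoyl chloride 5 in pyridine gives the 5-O-silyl 7-benzoate F11, and HF·pyridine in THF frees O5 to give 6.

**Further compounds**

F1 | step 9 | [3-acetoxy-6-hydroperoxy-4,5-(isopropylidenedioxy)cyclohex-1-en-1-yl]methyl benzoate, configuration as in 12 | CC(=O)O[C@@H]1C=C(COC(=O)c2ccccc2)[C@H](OO)[C@H]2OC(C)(C)O[C@@H]12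
F2 | step 9 | [3-acetoxy-6-hydroxy-4,5-(isopropylidenedioxy)cyclohex-1-en-1-yl]methyl benzoate, configuration as in 13 | CC(=O)O[C@@H]1C=C(COC(=O)c2ccccc2)[C@H](O)[C@H]2OC(C)(C)O[C@@H]12
F3 | step 9 | (3-acetoxy-4,5,6-trihydroxycyclohex-1-en-1-yl)methyl benzoate, configuration as in 13 | CC(=O)O[C@@H]1C=C(COC(=O)c2ccccc2)[C@H](O)[C@@H](O)[C@H]1O
F4 | step 9 | [3-acetoxy-6-hydroxy-4,5-(α-methoxybenzylidenedioxy)cyclohex-1-en-1-yl]methyl benzoate, both epimers at the orthoester carbon | CC(=O)O[C@@H]1C=C(COC(=O)c2ccccc2)[C@H](O)[C@H]2OC(OC)(c3ccccc3)O[C@@H]12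
F5 | step 8 | methyl 3-hydroxy-4,5-O-[(2S,3S)-2,3-dimethoxybutane-2,3-diyl]shikimate | COC(=O)C1=C[C@@H](O)[C@H]2O[C@](C)(OC)[C@@](C)(OC)O[C@@H]2C1
F6 | step 8 | 1-(hydroxymethyl)-3-hydroxy-4,5-O-[(2S,3S)-2,3-dimethoxybutane-2,3-diyl]cyclohex-1-ene, shikimate configuration | OCC1=C[C@@H](O)[C@H]2O[C@](C)(OC)[C@@](C)(OC)O[C@@H]2C1
F7 | step 8 | 3,7-di-O-benzoate of F6 | O=C(OCC1=C[C@@H](OC(=O)c3ccccc3)[C@H]2O[C@](C)(OC)[C@@](C)(OC)O[C@@H]2C1)c1ccccc1
F8 | step 8 | [3-(benzoyloxy)-4,5-dihydroxycyclohex-1-en-1-yl]methyl benzoate, shikimate configuration | O=C(OCC1=C[C@@H](OC(=O)c2ccccc2)[C@@H](O)[C@H](O)C1)c1ccccc1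
F9 | step 4 | methyl 5-O-(tert-butyldimethylsilyl)-3,4-O-isopropylidene shikimate | COC(=O)C1=C[C@H]2OC(C)(C)O[C@H]2[C@H](O[Si](C)(C)C(C)(C)C)C1
F10 | step 4 | 5-(tert-butyldimethylsilyloxy)-1-(hydroxymethyl)-3,4-(isopropylidenedioxy)cyclohex-1-ene, shikimate configuration | OCC1=C[C@H]2OC(C)(C)O[C@H]2[C@H](O[Si](C)(C)C(C)(C)C)C1
F11 | step 4 | [5-(tert-butyldimethylsilyloxy)-3,4-(isopropylidenedioxy)cyclohex-1-en-1-yl]methyl benzoate, shikimate configuration | O=C(OCC1=C[C@H]2OC(C)(C)O[C@H]2[C@H](O[Si](C)(C)C(C)(C)C)C1)c1ccccc1
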